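**Retrosynthetic overview**
- The target comes from its hepta-O-methyl ether by a final global demethylation.
- The methyl ether comes from a methoxyhydroquinone that carries a C-linked o-bromoaryl ring and an O-linked o,m-dibromoaryl ring. Twofold intramolecular Ullmann O-arylation closes the furan and the 1,4-dioxin together, and the surviving bromide then takes 3,5-dimethoxyphenol in the same pot.
- The hydroquinone comes from addition–elimination of a dibromodimethoxyphenoxide on an aryl bromo methoxy benzoquinone (first dioxin C–O bond), followed by reduction.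
- The arylquinone comes from acid-promoted conjugate arylation of 2-bromo-6-methoxybenzoquinone with 1-bromo-3,5-dimethoxybenzene (biaryl C–C bond).
- Ring order: the four benzene rings are bought; the furan and dioxin rings are formed last, in one operation.

Assumption: the target has no stereocentres (it is achiral), so no stereocontrol is needed; hindered biaryl axes in intermediates are racemic and disappear on furan closure.

**Step 1**
Reactants: 1 2-bromo-6-methoxyphenol
Product: 2 2-bromo-6-methoxycyclohexa-2,5-diene-1,4-dione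
Conditions: salcomine (5 mol%), O2 (1 atm), DMF, rt
Reagents that add atoms: dioxygen, O=O
Why: Co(salen)-catalysed aerobic para-oxidation of a 2,6-disubstituted phenol to the p-benzoquinone (the catalytic counterpart of the Teuber/Fremy oxidation).

**Step 2**
Reactants: 2 2-bromo-6-methoxycyclohexa-2,5-diene-1,4-dione (2.5 equiv); 3 1-bromo-3,5-dimethoxybenzene
Product: 5 2-bromo-3-(2-bromo-4,6-dimethoxyphenyl)-6-methoxycyclohexa-2,5-diene-1,4-dione, via arylhydroquinone 4 (not isolated)
Conditions: TFA–CH2Cl2 (1:4), 0 °C → rt
Reagents that add atoms: none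
Why: Acid-promoted Friedel–Crafts-type conjugate arylation of a quinone, in which the arene reacts through C2 (para to OMe, ortho to Br, as expected for its electrophilic substitution) at the free carbon of the bromo-alkene (the methoxy-alkene is deactivated as a vinylogous ester), and excess 2 re-oxidises the arylhydroquinone by quinone–hydroquinone redox exchange.

**Step 3**
Reactants: 6 2,4-dimethoxyphenol
Product: 7 2,3-dibromo-4,6-dimethoxyphenol
Conditions: NBS (2.0 equiv), MeCN, −10 °C → rt
Reagents that add atoms: N-bromosuccinimide, O=C1CCC(=O)N1Br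
Why: Electrophilic aromatic bromination at the two most activated and least hindered positions (ortho to OH; para/ortho to the OMe groups), leaving the CH flanked by two OMe groups untouched.

**Step 4**
Reactants: 5 2-bromo-3-(2-bromo-4,6-dimethoxyphenyl)-6-methoxycyclohexa-2,5-diene-1,4-dione; 7 2,3-dibromo-4,6-dimethoxyphenol
Product: 9 3-(2-bromo-4,6-dimethoxyphenyl)-2-(2,3-dibromo-4,6-dimethoxyphenoxy)-6-methoxybenzene-1,4-diol, via aryloxyquinone 8 (not isolated)
Conditions: Cs2CO3 (1.1 equiv), MeCN, 0 °C → rt; then aq. Na2S2O4, EtOAc, rt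
Reagents that add atoms: none
Why: Addition–elimination (vinylogous acyl substitution) of the phenoxide at the bromine-bearing quinone carbon forms the first dioxin C–O bond with fixed regiochemistry, and dithionite reduces the quinone to the hydroquinone.

**Step 5**
Reactants: 9 3-(2-bromo-4,6-dimethoxyphenyl)-2-(2,3-dibromo-4,6-dimethoxyphenoxy)-6-methoxybenzene-1,4-diol; 10 3,5-dimethoxyphenol
Product: 12 hepta-O-methyl ether of the target, via bromo pentacycle 11 (not isolated)
Conditions: CuI (20 mol%), 2,2,6,6-tetramethylheptane-3,5-dione (40 mol%), Cs2CO3 (6 equiv), degassed NMP, 100 °C; then 10 (3 equiv), 130 °C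
Reagents that add atoms: none
Why: Proposed new method: twofold intramolecular Ullmann O-arylation, in which the hydroquinone dianion displaces (Cu(I)/Cu(III) oxidative addition–reductive elimination) the ortho-bromide of the C-linked aryl ring to close the furan and the ortho-bromide of the O-linked aryl ring to close the 1,4-dioxin, each phenoxide being able to reach only one bromide, after which the remaining bromide undergoes intermolecular Ullmann etherification with 10; the closest known reactions are Cu-catalysed cyclisations of 2'-bromobiaryl-2-ols to dibenzofurans and of 2-(2-bromophenoxy)phenols to dibenzodioxins, and CuI/diketone diaryl ether synthesis.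

**Step 6**
Reactants: 12 hepta-O-methyl ether of the target
Product: 13 target CNP0256302.0
Conditions: BBr3 (15 equiv), CH2Cl2, −78 °C → rt; then MeOH, H2O, 0 °C (under Ar)
Reagents that add atoms: none
Why: BBr3 cleavage of all seven aryl methyl ethers, to which the diaryl ether, dibenzofuran and dibenzodioxin C–O bonds are inert.

**Compound list**
1 | 2-bromo-6-methoxyphenol | COc1cccc(Br)c1O | starting material
2 | 2-bromo-6-methoxycyclohexa-2,5-diene-1,4-dione | COC1=CC(=O)C=C(Br)C1=O | intermediate
3 | 1-bromo-3,5-dimethoxybenzene | COc1cc(Br)cc(OC)c1 | starting material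
4 | 2-bromo-3-(2-bromo-4,6-dimethoxyphenyl)-6-methoxybenzene-1,4-diol | COc1cc(O)c(-c2c(Br)cc(OC)cc2OC)c(Br)c1O | intermediate (not isolated)
5 | 2-bromo-3-(2-bromo-4,6-dimethoxyphenyl)-6-methoxycyclohexa-2,5-diene-1,4-dione | COC1=CC(=O)C(c2c(Br)cc(OC)cc2OC)=C(Br)C1=O | intermediate
6 | 2,4-dimethoxyphenol | COc1ccc(O)c(OC)c1 | starting material
7 | 2,3-dibromo-4,6-dimethoxyphenol | COc1cc(OC)c(Br)c(Br)c1O | intermediate
8 | 3-(2-bromo-4,6-dimethoxyphenyl)-2-(2,3-dibromo-4,6-dimethoxyphenoxy)-6-methoxycyclohexa-2,5-diene-1,4-dione | COC1=CC(=O)C(c2c(Br)cc(OC)cc2OC)=C(Oc2c(Br)c(Br)c(OC)cc2OC)C1=O | intermediate (not isolated)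
9 | 3-(2-bromo-4,6-dimethoxyphenyl)-2-(2,3-dibromo-4,6-dimethoxyphenoxy)-6-methoxybenzene-1,4-diol | COc1cc(O)c(-c2c(Br)cc(OC)cc2OC)c(Oc2c(Br)c(Br)c(OC)cc2OC)c1O | intermediate
10 | 3,5-dimethoxyphenol | COc1cc(O)cc(OC)c1 | starting material
11 | bromo pentacycle: benzofuran-fused dibenzo[1,4]dioxin core of the target with OMe at the five ring-OH positions and Br on the carbon that carries the aryloxy group in the target | COc1cc2oc3cc(OC)cc(OC)c3c2c2Oc3c(OC)cc(OC)c(Br)c3Oc12 | intermediate (not isolated)
12 | hepta-O-methyl ether of the target (11 with Br replaced by 3,5-dimethoxyphenoxy) | COc1cc2oc3cc(OC)cc(OC)c3c2c2Oc3c(OC)cc(OC)c(Oc4cc(OC)cc(OC)c4)c3Oc12 | intermediate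
13 | target CNP0256302.0: benzofuran-fused dibenzo[1,4]dioxin pentol bearing a 3,5-dihydroxyphenoxy group | Oc1cc(O)cc(Oc2c(O)cc(O)c3c2Oc2c(O)cc4oc5cc(O)cc(O)c5c4c2O3)c1 | target

**Step count and risks**
Total steps: 6. Longest linear sequence: 5 (steps 1, 2, 4, 5, 6; step 3 is a one-step side branch).

Step 5 is the most likely to fail. The electron-rich hydroquinone dianion may be oxidised or debrominated before both hindered closures and the hindered intermolecular coupling are complete. The fallback builds the dioxin by homodimerisation and the furan by acid, so no hydroquinone meets copper. It sets out from 6 and comes back at 13: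
- ortho-bromination of 6 (NBS, cat. i-Pr2NH, CH2Cl2) gives 2-bromo-4,6-dimethoxyphenol F3;
- Ullmann self-condensation (CuI, Cs2CO3, NMP/pyridine, 140 °C) gives the head-to-tail dimer 1,3,6,8-tetramethoxydibenzo[b,e][1,4]dioxine F4;
- NBS (2 equiv) gives 4,9-dibromo-1,3,6,8-tetramethoxydibenzo[b,e][1,4]dioxine F5 (para to OMe on each ring);
- mono-Ullmann coupling with 10 (F5 in excess and recovered) gives 4-bromo-9-(3,5-dimethoxyphenoxy)-1,3,6,8-tetramethoxydibenzo[b,e][1,4]dioxine F6;
- Suzuki coupling with 2,4,6-trimethoxyphenylboronic acid (Pd/SPhos, K3PO4) gives 9-(3,5-dimethoxyphenoxy)-1,3,6,8-tetramethoxy-4-(2,4,6-trimethoxyphenyl)dibenzo[b,e][1,4]dioxine F7;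
- 48% HBr/AcOH at reflux removes all nine methyl groups and closes the furan by dehydration, giving 13.

Step 2 is the second risk. 1-Bromo-3,5-dimethoxybenzene is a modest nucleophile and could add para to Br or displace the quinone bromide, and the redox exchange may stop short of full oxidation to 5. The fallback gives up the aryl bromide as furan precursor. It sets out from 2 and comes back at 11:
- 2 reacts 1:1 with the far more nucleophilic 10 (AcOH, cat. H2SO4, rt); ortho-C-arylation next to the C–Br carbon and in situ cyclodehydration give 1-bromo-3,7,9-trimethoxydibenzo[b,d]furan-2-ol F1;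
- copper-mediated cross-condensation of F1 with excess 7 (CuI, Cs2CO3, NMP, 130 °C; each phenoxide displaces the other ring's ortho-bromide, head-to-tail) closes the dioxin and gives 11, which is taken on as in the second stage of step 5.

Step 4 is the third risk. The phenoxide must attack a quinone carbon flanked by a di-ortho-substituted aryl group, and electron transfer or attack at the free CH may compete. The fallback reverses the order of C–O and C–C bond formation. It sets out from 2 and 7 and comes back at 9:
- addition–elimination of 7 on the unhindered quinone 2 (Cs2CO3, MeCN, 0 °C) gives 2-(2,3-dibromo-4,6-dimethoxyphenoxy)-6-methoxycyclohexa-2,5-diene-1,4-dione F2;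
- acid-promoted conjugate arylation of F2 with 3 (TFA–CH2Cl2) at the CH next to the aryloxy-bearing carbon gives hydroquinone 9 directly, without an oxidant.

**Further compounds**
F1 | step 2 | 1-bromo-3,7,9-trimethoxydibenzo[b,d]furan-2-ol | COc1cc2oc3cc(OC)cc(OC)c3c2c(Br)c1O
F2 | step 4 | 2-(2,3-dibromo-4,6-dimethoxyphenoxy)-6-methoxycyclohexa-2,5-diene-1,4-dione | COC1=CC(=O)C=C(Oc2c(Br)c(Br)c(OC)cc2OC)C1=O
F3 | step 5 | 2-bromo-4,6-dimethoxyphenol | COc1cc(OC)c(O)c(Br)c1
F4 | step 5 | 1,3,6,8-tetramethoxydibenzo[b,e][1,4]dioxine | COc1cc(OC)c2Oc3cc(OC)cc(OC)c3Oc2c1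
F5 | step 5 | 4,9-dibromo-1,3,6,8-tetramethoxydibenzo[b,e][1,4]dioxine | COc1cc(OC)c2Oc3c(Br)c(OC)cc(OC)c3Oc2c1Br
F6 | step 5 | 4-bromo-9-(3,5-dimethoxyphenoxy)-1,3,6,8-tetramethoxydibenzo[b,e][1,4]dioxine | COc1cc(OC)c2Oc3c(Oc4cc(OC)cc(OC)c4)c(OC)cc(OC)c3Oc2c1Br
F7 | step 5 | 9-(3,5-dimethoxyphenoxy)-1,3,6,8-tetramethoxy-4-(2,4,6-trimethoxyphenyl)dibenzo[b,e][1,4]dioxine | COc1cc(OC)c2Oc3c(Oc4cc(OC)cc(OC)c4)c(OC)cc(OC)c3Oc2c1-c1c(OC)cc(OC)cc1OC
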